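**Plan** (ring numbering: C1 bears CH2OH, C1=C2, C4 is the stereocentre, C7=C8, C11=C12)
1. C13–C14 is the middle σ-bond of the 1,5-diene C2=C1–C14–C13–C12=C11, and C1 also carries the CH2O group. This is a [3,3] retron: the carbocycle is cut back to a 14-membered lactone in which a temporary O–C(=O) bridge links C2 (carbinol carbon carrying the C1=C14H2 vinyl unit) to C13 (made acidic by PhSO2).
2. Further cuts: lactone C–O, C13–CO2H (CO2), C1–C2 (alkenyl addition to a C2 aldehyde) and C6–C7 (sp3–sp2 coupling). These give western ester 8 (ring atoms C2–C6 plus the side chain) and eastern iodoalkenyl sulfone 13 (C7–C13).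
3. Forward: 8 and 13 are made separately and joined at C6–C7; the chain is extended at C2, carboxylated at C13 and lactonised. A ring-contracting decarboxylative Claisen shift then closes the 14-membered carbocycle; the sulfone and silyl groups are removed last.
4. Stereochemistry: C4 from an iridium-catalysed asymmetric allylic alkylation; 11E from geraniol; 7Z from a Z-iodoalkene coupled with retention; the C1=C2 geometry (C3 trans to C14) from the chair transition state of the key shift. The carbinol and sulfonyl centres are transient.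

Key step: step 16

Remark: compounds 19 to 24 are carried as epimer mixtures at the carbinol and/or sulfonyl carbon, so their SMILES leave these centres open; both centres are destroyed later.
Remark: the (S,S,S) ligand in step 4 is assumed to give (3R)-7 by analogy with cinnamyl carbonates; if the sense is opposite, the enantiomeric ligand is used.

Step 1
Reactants: 1 6-methylhept-5-en-2-one
Product: 2 6-methylhepta-1,5-dien-2-yl trifluoromethanesulfonate
Conditions: LDA, THF, −78 °C; then PhNTf2, −78 to 0 °C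
Reagents that add atoms: N-phenylbis(trifluoromethanesulfonimide), O=S(=O)(N(c1ccccc1)S(=O)(=O)C(F)(F)F)C(F)(F)F
Why: Kinetic deprotonation of the methyl ketone at the methyl group followed by O-triflation should give the terminal enol triflate (kinetic enolate trapping).

Step 2
Reactants: 2 6-methylhepta-1,5-dien-2-yl trifluoromethanesulfonate; 3 (2E)-3-(tributylstannyl)prop-2-en-1-ol
Product: 4 (2E)-8-methyl-4-methylidenenona-2,7-dien-1-ol
Conditions: Pd(PPh3)4 (5 mol %), LiCl, THF, 65 °C
Reagents that add atoms: none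
Why: Stille coupling of an enol triflate with an alkenylstannane keeps the E geometry of the stannane and tolerates the free alcohol.

Step 3
Reactants: 4 (2E)-8-methyl-4-methylidenenona-2,7-dien-1-ol
Product: 5 methyl (2E)-8-methyl-4-methylidenenona-2,7-dien-1-yl carbonate
Conditions: ClCO2Me, pyridine, CH2Cl2, 0 °C
Reagents that add atoms: methyl chloroformate, COC(=O)Cl
Why: O-acylation of the primary allylic alcohol installs the carbonate leaving group for the allylic substitution.

Step 4
Reactants: 5 methyl (2E)-8-methyl-4-methylidenenona-2,7-dien-1-yl carbonate; 6 dimethyl malonate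
Product: 7 dimethyl 2-[(3R)-8-methyl-4-methylidenenona-1,7-dien-3-yl]propanedioate
Conditions: [Ir(cod)Cl]2 (2 mol %), (S)-BINOL-derived N,N-bis[(S)-1-phenylethyl]phosphoramidite (4 mol %), TBD (8 mol %), THF, rt
Reagents that add atoms: none
Why: Iridium-catalysed asymmetric allylic alkylation should deliver the malonate to the substituted allyl terminus, giving the branched 1,4-diene with the C-3 stereocentre set by the chiral phosphoramidite (catalyst control).

Step 5
Reactants: 7 dimethyl 2-[(3R)-8-methyl-4-methylidenenona-1,7-dien-3-yl]propanedioate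
Product: 8 methyl (3S)-3-ethenyl-8-methyl-4-methylidenenon-7-enoate
Conditions: LiCl, H2O, DMSO, 150 °C
Reagents that add atoms: none
Why: Krapcho dealkoxycarbonylation removes one ester under neutral conditions that should leave the non-acidic bis-allylic stereocentre untouched.

Step 6
Reactants: 9 (2E)-1-bromo-3,7-dimethylocta-2,6-diene (geranyl bromide)
Product: 10 {[(2E)-3,7-dimethylocta-2,6-dien-1-yl]sulfonyl}benzene
Conditions: PhSO2Na, DMF, rt
Reagents that add atoms: sodium benzenesulfinate, [Na+].[O-]S(=O)c1ccccc1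
Why: SN2 S-alkylation of the sulfinate at the primary allylic bromide keeps the 2E alkene.

Step 7
Reactants: 10 {[(2E)-3,7-dimethylocta-2,6-dien-1-yl]sulfonyl}benzene
Product: 11 2,2-dimethyl-3-[(3E)-3-methyl-5-(phenylsulfonyl)pent-3-en-1-yl]oxirane (racemic)
Conditions: mCPBA, CH2Cl2, 0 °C
Reagents that add atoms: 3-chloroperbenzoic acid, OOC(=O)c1cccc(Cl)c1
Why: Prilezhaev epoxidation should select the distal trisubstituted alkene, because the 2,3-alkene is deactivated by the allylic sulfonyl group.

Step 8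
Reactants: 11 2,2-dimethyl-3-[(3E)-3-methyl-5-(phenylsulfonyl)pent-3-en-1-yl]oxirane
Product: 12 (4E)-4-methyl-6-(phenylsulfonyl)hex-4-enal
Conditions: H5IO6, THF–H2O, 0 °C to rt
Reagents that add atoms: none
Why: Periodic acid opens the epoxide to the diol and cleaves it (glycol cleavage) to the aldehyde and acetone.

Step 9
Reactants: 12 (4E)-4-methyl-6-(phenylsulfonyl)hex-4-enal
Product: 13 {[(2E,6Z)-7-iodo-3-methylocta-2,6-dien-1-yl]sulfonyl}benzene
Conditions: EtPPh3I, n-BuLi, THF, rt; I2, −78 °C; NaHMDS, −20 °C; then 12, −78 °C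
Reagents that add atoms: ethyltriphenylphosphonium iodide, CC[P+](c1ccccc1)(c1ccccc1)c1ccccc1.[I-]; iodine, [I][I]
Why: Stork–Zhao olefination with the α-iodo ylide should give the Z-configured 2-iodoalkene (iodine cis to the chain) under kinetic Wittig control.

Step 10
Reactants: 8 methyl (3S)-3-ethenyl-8-methyl-4-methylidenenon-7-enoate; 13 {[(2E,6Z)-7-iodo-3-methylocta-2,6-dien-1-yl]sulfonyl}benzene
Product: 15 methyl (3R,6Z,10E)-6,10-dimethyl-3-(6-methylhepta-1,5-dien-2-yl)-12-(phenylsulfonyl)dodeca-6,10-dienoate, via alkyldisiamylborane 14 (not isolated)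
Conditions: disiamylborane (from BH3·THF and 2-methylbut-2-ene), THF, 0 °C; then 13, Pd(dppf)Cl2 (5 mol %), AsPh3, Cs2CO3, DMF–H2O, rt
Reagents that add atoms: none
Why: The hindered dialkylborane should hydroborate only the monosubstituted vinyl group, and the B-alkyl Suzuki–Miyaura coupling replaces iodine with retention, giving the 6Z trisubstituted alkene.

Step 11
Reactants: 15 methyl (3R,6Z,10E)-6,10-dimethyl-3-(6-methylhepta-1,5-dien-2-yl)-12-(phenylsulfonyl)dodeca-6,10-dienoate
Product: 16 (3R,6Z,10E)-6,10-dimethyl-3-(6-methylhepta-1,5-dien-2-yl)-12-(phenylsulfonyl)dodeca-6,10-dienal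
Conditions: DIBAL-H (1.1 equiv), CH2Cl2, −78 °C; aq. potassium sodium tartrate
Reagents that add atoms: none
Why: Partial ester reduction stops at the aluminium hemiacetal at low temperature and should release the aldehyde on work-up.

Step 12
Reactants: 17 2-bromoprop-2-en-1-ol
Product: 18 [(2-bromoprop-2-en-1-yl)oxy](tert-butyl)dimethylsilane
Conditions: TBSCl, imidazole, CH2Cl2, rt
Reagents that add atoms: tert-butyldimethylsilyl chloride, CC(C)(C)[Si](C)(C)Cl
Why: Standard O-silylation of the primary alcohol.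

Step 13
Reactants: 16 (3R,6Z,10E)-6,10-dimethyl-3-(6-methylhepta-1,5-dien-2-yl)-12-(phenylsulfonyl)dodeca-6,10-dienal; 18 [(2-bromoprop-2-en-1-yl)oxy](tert-butyl)dimethylsilane
Product: 19 (5R,8Z,12E)-2-{[tert-butyl(dimethyl)silyl]oxymethyl}-8,12-dimethyl-5-(6-methylhepta-1,5-dien-2-yl)-14-(phenylsulfonyl)tetradeca-1,8,12-trien-3-ol (both C-3 epimers)
Conditions: CrCl2 (4 equiv), NiCl2 (2 mol %), DMF, rt
Reagents that add atoms: none
Why: Nozaki–Hiyama–Kishi alkenylation adds the bromoalkene to the aldehyde without touching the acidic allyl sulfone; the new carbinol centre is not controlled because it is destroyed in step 16.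

Step 14
Reactants: 19 (5R,8Z,12E)-2-{[tert-butyl(dimethyl)silyl]oxymethyl}-8,12-dimethyl-5-(6-methylhepta-1,5-dien-2-yl)-14-(phenylsulfonyl)tetradeca-1,8,12-trien-3-ol
Product: 20 (3E,7Z,11R)-14-{[tert-butyl(dimethyl)silyl]oxymethyl}-13-hydroxy-4,8-dimethyl-11-(6-methylhepta-1,5-dien-2-yl)-2-(phenylsulfonyl)pentadeca-3,7,14-trienoic acid (epimers at C-2 and C-13)
Conditions: n-BuLi (2.1 equiv), THF, −78 °C; CO2; aq. HCl to pH 3, 0 °C
Reagents that add atoms: carbon dioxide, O=C=O
Why: After O-deprotonation the allyl sulfone is lithiated and carboxylated at the sulfonyl carbon (α-carboxylation of a sulfonyl carbanion); any carbonate formed at oxygen reverts on acidification.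

Step 15
Reactants: 20 (3E,7Z,11R)-14-{[tert-butyl(dimethyl)silyl]oxymethyl}-13-hydroxy-4,8-dimethyl-11-(6-methylhepta-1,5-dien-2-yl)-2-(phenylsulfonyl)pentadeca-3,7,14-trienoic acid
Product: 21 (4E,8Z,12R)-14-(3-{[tert-butyl(dimethyl)silyl]oxy}prop-1-en-2-yl)-5,9-dimethyl-12-(6-methylhepta-1,5-dien-2-yl)-3-(phenylsulfonyl)-1-oxacyclotetradeca-4,8-dien-2-one (epimers at C-3 and C-14)
Conditions: DCC, PPTS (cat.), CH2Cl2, syringe-pump addition to 1 mM, rt
Reagents that add atoms: none
Why: Carbodiimide macrolactonisation of the strongly activated α-sulfonyl acid under base-free high dilution should give the 14-membered lactone without moving the β,γ-alkene.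

Step 16
Reactants: 21 (4E,8Z,12R)-14-(3-{[tert-butyl(dimethyl)silyl]oxy}prop-1-en-2-yl)-5,9-dimethyl-12-(6-methylhepta-1,5-dien-2-yl)-3-(phenylsulfonyl)-1-oxacyclotetradeca-4,8-dien-2-one
Product: 24 tert-butyl{[(1Z,4R,7Z,11E)-7,11-dimethyl-4-(6-methylhepta-1,5-dien-2-yl)-13-(phenylsulfonyl)cyclotetradeca-1,7,11-trien-1-yl]methoxy}dimethylsilane (C-13 epimers), via silyl ketene acetal 22 (not isolated), via silyl ester 23 (not isolated)
Conditions: BSA (0.2 equiv), KOAc (0.1 equiv), toluene, 110 °C
Reagents that add atoms: none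
Why: Proposed new method: acetate with BSA enolises the doubly activated sulfonyl ester C–H and silylates it to ketene acetal 22, whose C=C and the exocyclic 2-substituted vinyl group on the carbinol carbon sit 1,6 across the ester, so a [3,3] (Ireland–Claisen) shift joins the sulfonyl carbon to the terminal methylene carbon and breaks the carbinol C–O bond; acetate then desilylates ester 23, which loses CO2 to a sulfonyl-stabilised carbanion that is protonated at the sulfonyl carbon. The closest known reaction types are the Ireland–Claisen ring contraction of macrolactones carrying an alkenyl group on the carbinol carbon and the decarboxylative Claisen rearrangement of acyclic allyl arylsulfonylacetates under BSA/KOAc; their use on a macrolactone with an alkenyl group at the sulfonyl carbon has not been shown. The 14-membered carbocycle is closed by a transannular [3,3]-sigmatropic shift in which the O–C(=O) unit leaves the ring and the two vinyl carbons enter it (14 to 14). No lasting stereocentre forms (the sulfonyl carbon is epimeric and becomes CH2 in step 17); the geometry of the new trisubstituted alkene is set by a chair transition state with the ring CH2 on the carbinol carbon equatorial, which places it trans to the new bond and cis to CH2OTBS for either carbinol epimer. The step needs the shift to outrun ionisation of the allylic ester and E/Z erosion of the adjacent 11,12-alkene through the delocalised anion; weakly basic acetate, a non-polar solvent and the neutral silyl ketene acetal should secure this.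

Step 17
Reactants: 24 tert-butyl{[(1Z,4R,7Z,11E)-7,11-dimethyl-4-(6-methylhepta-1,5-dien-2-yl)-13-(phenylsulfonyl)cyclotetradeca-1,7,11-trien-1-yl]methoxy}dimethylsilane
Product: 25 tert-butyl{[(1Z,4R,7Z,11E)-7,11-dimethyl-4-(6-methylhepta-1,5-dien-2-yl)cyclotetradeca-1,7,11-trien-1-yl]methoxy}dimethylsilane
Conditions: Pd(dppp)Cl2 (5 mol %), LiBHEt3, THF, 0 °C
Reagents that add atoms: none
Why: Palladium-catalysed hydride desulfonylation (allylic reduction via a π-allyl complex) should deliver hydride to the less substituted terminus, so the 11E trisubstituted alkene stays in place.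

Step 18
Reactants: 25 tert-butyl{[(1Z,4R,7Z,11E)-7,11-dimethyl-4-(6-methylhepta-1,5-dien-2-yl)cyclotetradeca-1,7,11-trien-1-yl]methoxy}dimethylsilane
Product: 26 [(1Z,4R,7Z,11E)-7,11-dimethyl-4-(6-methylhepta-1,5-dien-2-yl)cyclotetradeca-1,7,11-trien-1-yl]methanol
Conditions: TBAF, THF, rt
Reagents that add atoms: none
Why: Fluoride-mediated desilylation frees the primary allylic alcohol.

**Compound list**
1 | 6-methylhept-5-en-2-one | CC(=O)CCC=C(C)C | starting material
2 | 6-methylhepta-1,5-dien-2-yl trifluoromethanesulfonate | C=C(CCC=C(C)C)OS(=O)(=O)C(F)(F)F | intermediate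
3 | (2E)-3-(tributylstannyl)prop-2-en-1-ol | CCCC[Sn](CCCC)(CCCC)/C=C/CO | starting material
4 | (2E)-8-methyl-4-methylidenenona-2,7-dien-1-ol | C=C(CCC=C(C)C)/C=C/CO | intermediate
5 | methyl (2E)-8-methyl-4-methylidenenona-2,7-dien-1-yl carbonate | C=C(CCC=C(C)C)/C=C/COC(=O)OC | intermediate
6 | dimethyl malonate | COC(=O)CC(=O)OC | starting material
7 | dimethyl 2-[(3R)-8-methyl-4-methylidenenona-1,7-dien-3-yl]propanedioate | C=C(CCC=C(C)C)[C@H](C=C)C(C(=O)OC)C(=O)OC | intermediate
8 | methyl (3S)-3-ethenyl-8-methyl-4-methylidenenon-7-enoate | C=C(CCC=C(C)C)[C@H](C=C)CC(=O)OC | intermediate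
9 | (2E)-1-bromo-3,7-dimethylocta-2,6-diene (geranyl bromide) | CC(C)=CCC/C(C)=C/CBr | starting material
10 | {[(2E)-3,7-dimethylocta-2,6-dien-1-yl]sulfonyl}benzene | CC(C)=CCC/C(C)=C/CS(=O)(=O)c1ccccc1 | intermediate
11 | 2,2-dimethyl-3-[(3E)-3-methyl-5-(phenylsulfonyl)pent-3-en-1-yl]oxirane (racemic) | CC1(C)OC1CC/C(C)=C/CS(=O)(=O)c1ccccc1 | intermediate
12 | (4E)-4-methyl-6-(phenylsulfonyl)hex-4-enal | O=CCC/C(C)=C/CS(=O)(=O)c1ccccc1 | intermediate
13 | {[(2E,6Z)-7-iodo-3-methylocta-2,6-dien-1-yl]sulfonyl}benzene | C/C(I)=C/CC/C(C)=C/CS(=O)(=O)c1ccccc1 | intermediate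
14 | methyl (3R)-3-{2-[bis(3-methylbutan-2-yl)boranyl]ethyl}-8-methyl-4-methylidenenon-7-enoate | C=C(CCC=C(C)C)[C@H](CCB(C(C)C(C)C)C(C)C(C)C)CC(=O)OC | intermediate
15 | methyl (3R,6Z,10E)-6,10-dimethyl-3-(6-methylhepta-1,5-dien-2-yl)-12-(phenylsulfonyl)dodeca-6,10-dienoate | C=C(CCC=C(C)C)[C@H](CC/C(C)=C\CC/C(C)=C/CS(=O)(=O)c1ccccc1)CC(=O)OC | intermediate
16 | (3R,6Z,10E)-6,10-dimethyl-3-(6-methylhepta-1,5-dien-2-yl)-12-(phenylsulfonyl)dodeca-6,10-dienal | C=C(CCC=C(C)C)[C@H](CC/C(C)=C\CC/C(C)=C/CS(=O)(=O)c1ccccc1)CC=O | intermediate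
17 | 2-bromoprop-2-en-1-ol | C=C(Br)CO | starting material
18 | [(2-bromoprop-2-en-1-yl)oxy](tert-butyl)dimethylsilane | C=C(Br)CO[Si](C)(C)C(C)(C)C | intermediate
19 | (5R,8Z,12E)-2-{[tert-butyl(dimethyl)silyl]oxymethyl}-8,12-dimethyl-5-(6-methylhepta-1,5-dien-2-yl)-14-(phenylsulfonyl)tetradeca-1,8,12-trien-3-ol (both C-3 epimers) | C=C(CCC=C(C)C)[C@H](CC/C(C)=C\CC/C(C)=C/CS(=O)(=O)c1ccccc1)CC(O)C(=C)CO[Si](C)(C)C(C)(C)C | intermediate
20 | (3E,7Z,11R)-14-{[tert-butyl(dimethyl)silyl]oxymethyl}-13-hydroxy-4,8-dimethyl-11-(6-methylhepta-1,5-dien-2-yl)-2-(phenylsulfonyl)pentadeca-3,7,14-trienoic acid (epimers at C-2 and C-13) | C=C(CCC=C(C)C)[C@H](CC/C(C)=C\CC/C(C)=C/C(C(=O)O)S(=O)(=O)c1ccccc1)CC(O)C(=C)CO[Si](C)(C)C(C)(C)C | intermediate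
21 | (4E,8Z,12R)-14-(3-{[tert-butyl(dimethyl)silyl]oxy}prop-1-en-2-yl)-5,9-dimethyl-12-(6-methylhepta-1,5-dien-2-yl)-3-(phenylsulfonyl)-1-oxacyclotetradeca-4,8-dien-2-one (epimers at C-3 and C-14) | C=C(CCC=C(C)C)[C@@H]1CC/C(C)=C\CC/C(C)=C/C(S(=O)(=O)c2ccccc2)C(=O)OC(C(=C)CO[Si](C)(C)C(C)(C)C)C1 | intermediate
22 | O-trimethylsilyl ketene acetal of lactone 21 (C2=C3 double bond, C-2 bears OSiMe3; C-14 epimers) | C=C(CCC=C(C)C)[C@@H]1CC/C(C)=C\CC/C(C)=C/C(S(=O)(=O)c2ccccc2)=C(O[Si](C)(C)C)OC(C(=C)CO[Si](C)(C)C(C)(C)C)C1 | intermediate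
23 | trimethylsilyl ester of the C-13 carboxylic acid of 24 (C-13 bears CO2SiMe3 and SO2Ph; epimers) | C=C(CCC=C(C)C)[C@H]1C/C=C(\CO[Si](C)(C)C(C)(C)C)CC(C(=O)O[Si](C)(C)C)(S(=O)(=O)c2ccccc2)/C=C(\C)CC/C=C(/C)CC1 | intermediate
24 | tert-butyl{[(1Z,4R,7Z,11E)-7,11-dimethyl-4-(6-methylhepta-1,5-dien-2-yl)-13-(phenylsulfonyl)cyclotetradeca-1,7,11-trien-1-yl]methoxy}dimethylsilane (C-13 epimers) | C=C(CCC=C(C)C)[C@H]1C/C=C(\CO[Si](C)(C)C(C)(C)C)CC(S(=O)(=O)c2ccccc2)/C=C(\C)CC/C=C(/C)CC1 | intermediate
25 | tert-butyl{[(1Z,4R,7Z,11E)-7,11-dimethyl-4-(6-methylhepta-1,5-dien-2-yl)cyclotetradeca-1,7,11-trien-1-yl]methoxy}dimethylsilane | C=C(CCC=C(C)C)[C@H]1C/C=C(\CO[Si](C)(C)C(C)(C)C)CC/C=C(\C)CC/C=C(/C)CC1 | intermediate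
26 | [(1Z,4R,7Z,11E)-7,11-dimethyl-4-(6-methylhepta-1,5-dien-2-yl)cyclotetradeca-1,7,11-trien-1-yl]methanol | C=C(CCC=C(C)C)[C@H]1C/C=C(\CO)CC/C=C(\C)CC/C=C(/C)CC1 | target

**Totals**
Total step count: 18. Longest linear sequence: 13 steps (steps 1–5, 10, 11, 13–18).

**Steps most likely to fail**

Step 16 (proposed new method). The allylic ester may ionise to an ion pair and recombine without regio- or stereocontrol. The 11,12-alkene may lose its geometry through reversible deprotonation at 110 °C. The macrocycle may also disfavour the chair and let a boat path give the geometric isomer. The fallback forms the same bond by a known intramolecular sulfone alkylation. It sets out from aldehyde 16. Wittig olefination with methyl 3-(benzyloxy)-2-(triphenylphosphoranylidene)propanoate F1 (from methyl (triphenylphosphoranylidene)acetate and benzyl chloromethyl ether) should give the E-enoate F2, with the chain cis to CH2OBn. DIBAL-H reduction gives allylic alcohol F3, and MsCl/Et3N followed by LiBr gives allylic bromide F4. LDA in THF at 1 mM (−78 to 0 °C) should close the ring by SN2 attack of the sulfonyl carbanion, giving macrocyclic sulfone benzyl ether F5. Pd(dppp)Cl2/LiBHEt3 then gives benzyl ether F6, and lithium di-tert-butylbiphenylide at −78 °C removes the benzyl group, rejoining the route at 26.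

Step 15. Intermolecular esterification may give oligomers, the acid may decarboxylate early, or the β,γ-alkene may migrate into conjugation. The fallback closes the lactone at carbon instead of oxygen. It sets out from alcohol 19, which is converted with carbonyldiimidazole into imidazole-1-carboxylate F7. LiHMDS (2.2 equiv) in THF at high dilution should then acylate the sulfonyl carbanion intramolecularly, rejoining the route at lactone 21 (this also bypasses step 14).

Step 10. The 1,1-disubstituted alkene may be hydroborated in competition. Transfer of the primary alkyl group from the hindered borane to palladium may also be slow, so that protodeiodination or ionisation of the allylic sulfone by zerovalent palladium competes. The fallback uses an organozinc instead. It sets out from ester 8: hydroboration with disiamylborane followed by I2/NaOMe should give methyl (3S)-3-(2-iodoethyl)-8-methyl-4-methylidenenon-7-enoate F8. Zinc insertion (Zn, LiCl, THF) gives alkylzinc iodide F9, and Negishi coupling with 13 (Pd(PPh3)4) rejoins the route at 15.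

Further compounds
F1 | step 16 | methyl 3-(benzyloxy)-2-(triphenylphosphoranylidene)propanoate | COC(=O)C(COCc1ccccc1)=P(c1ccccc1)(c1ccccc1)c1ccccc1
F2 | step 16 | methyl (2E,5R,8Z,12E)-2-[(benzyloxy)methyl]-8,12-dimethyl-5-(6-methylhepta-1,5-dien-2-yl)-14-(phenylsulfonyl)tetradeca-2,8,12-trienoate | C=C(CCC=C(C)C)[C@H](CC/C(C)=C\CC/C(C)=C/CS(=O)(=O)c1ccccc1)C/C=C(\COCc1ccccc1)C(=O)OC
F3 | step 16 | (2Z,5R,8Z,12E)-2-[(benzyloxy)methyl]-8,12-dimethyl-5-(6-methylhepta-1,5-dien-2-yl)-14-(phenylsulfonyl)tetradeca-2,8,12-trien-1-ol | C=C(CCC=C(C)C)[C@H](CC/C(C)=C\CC/C(C)=C/CS(=O)(=O)c1ccccc1)C/C=C(\COCc1ccccc1)CO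
F4 | step 16 | allylic bromide of F3 (CH2OH replaced by CH2Br) | C=C(CCC=C(C)C)[C@H](CC/C(C)=C\CC/C(C)=C/CS(=O)(=O)c1ccccc1)C/C=C(\COCc1ccccc1)CBr
F5 | step 16 | ({[(1Z,4R,7Z,11E)-7,11-dimethyl-4-(6-methylhepta-1,5-dien-2-yl)-13-(phenylsulfonyl)cyclotetradeca-1,7,11-trien-1-yl]methoxy}methyl)benzene (C-13 epimers) | C=C(CCC=C(C)C)[C@H]1C/C=C(\COCc2ccccc2)CC(S(=O)(=O)c2ccccc2)/C=C(\C)CC/C=C(/C)CC1
F6 | step 16 | ({[(1Z,4R,7Z,11E)-7,11-dimethyl-4-(6-methylhepta-1,5-dien-2-yl)cyclotetradeca-1,7,11-trien-1-yl]methoxy}methyl)benzene | C=C(CCC=C(C)C)[C@H]1C/C=C(\COCc2ccccc2)CC/C=C(\C)CC/C=C(/C)CC1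
F7 | step 15 | imidazole-1-carboxylate of alcohol 19 (both carbinol epimers) | C=C(CCC=C(C)C)[C@H](CC/C(C)=C\CC/C(C)=C/CS(=O)(=O)c1ccccc1)CC(OC(=O)n1ccnc1)C(=C)CO[Si](C)(C)C(C)(C)C
F8 | step 10 | methyl (3S)-3-(2-iodoethyl)-8-methyl-4-methylidenenon-7-enoate | C=C(CCC=C(C)C)[C@H](CCI)CC(=O)OC
F9 | step 10 | alkylzinc iodide from F8 (CH2I replaced by CH2ZnI) | C=C(CCC=C(C)C)[C@H](CC[Zn]I)CC(=O)OC
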